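(The runs come from a simulation for an exercise, and the scatter is random.)

In a one-step world substrate would become target and stay target, so one rate and one ceiling would describe a flask; the eta run below already asks for more, because substrate falls faster than target rises.

| setting | eta | larch | alder | elm | oak | cedar | birch |
|---|---|---|---|---|---|---|---|
| substrate | 0.11 M | 0.10 M | 0.40 M | 0.10 M | 0.10 M | 0.050 M | 0.10 M |
| partner | 0.060 M | 0.0300 M | 0.200 M | 0.100 M | 0.0600 M | 0.0600 M | 0.0600 M |
| free catalyst | 0.14 mM | 0.60 mM | 0.050 mM | 0.040 mM | 0.14 mM | 0.14 mM | 0.30 mM |
| remark | run made earlier |  |  |  |  |  |  |
| time |  | 40 h | 40 h | 40 h | 40 h | 40 h | 40 h |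

- eta (time / h: target / %, substrate / %): 0.500: 2.7, 96.7; 1.50: 7.9, 92.5; 3.00: 13.4, 84.0; 4.00: 17.9, 78.8; 6.00: 26.5, 69.0; 8.00: 34.9, 58.8

(scatter of a reading: 0.3 percentage points)

- the earlier runs were read with a standard deviation of 0.3 percentage points
- no earlier run changes the charge of free catalyst; that part of a forecast is a guess

1. the flasks by amount of target, in percent of the substrate charged, highest first, at 40 h (larch / alder / elm / oak / cedar / birch)
2. the same order at 2.0 h (larch / alder / elm / oak / cedar / birch)
3. the amount of target, in percent of the substrate charged of the flask you put first, at 40 h
4. the amount of target, in percent of the substrate charged of the flask you put last, at 40 h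

Here is my own reckoning, as a ladder of clocks from the fastest up. Target climbs nearly straight in the eta run, reaching 34.9% at 8.00 h, which gives a turnover of 34.3 h⁻¹ per catalyst, or one cycle in 1.75 min, if rate follows catalyst, which is a guess. On the next rung stands the partner clock, the time to spend the partner charge at one partner per target: 1.46 h in larch, where partner looks like the limiting reagent, 12.5 h in oak, and 117 h in alder, longer than the 40 h allowed.

The top rung comes from the gap of substrate lost but not found as target, 3.30% at 4.00 h and 6.30% at 8.00 h. The forecast calls it a side path; I wager instead on target attacked by further partner, and with a scatter of 0.3 percentage points that stays a wager. Around 6.00 h the gap then gives target a rough life of 35.3 h at about 21.0 mM of partner, and if the attack is first order in partner, as I assume, that life comes to 3.70 h at alder's charge, shorter than alder's partner clock.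

Partner clock over target life comes to 31.5 in alder, and this ratio is what I carry, the spoil number. It sets attack against making at the charge, and during a run that comparison drifts as target builds and partner falls. It is 0.0591 in larch and 1.01 in oak, so I expect alder to end well under its clock's promise.

The forecast says “the rate looks zero order in both” and gives cedar > birch > oak > elm > larch > alder at 40 h, larch > birch > cedar > oak > elm > alder at 2.0 h, 85% for the first flask and 17% for the last.

The flasks give cedar > birch > oak > larch > elm > alder at 40 h and larch > birch > cedar > oak > elm > alder at 2.0 h, with 74.9% and 6.55%.

    substrate + free catalyst ⇌ catalyst intermediate A (K = 880 M⁻¹, k = 1800 M⁻¹ h⁻¹)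
    partner + catalyst intermediate A → catalyst intermediate B (k = 3.20 × 10⁵ M⁻¹ h⁻¹)
    catalyst intermediate B → released group + catalyst intermediate C (k = 240 h⁻¹)
    catalyst intermediate C → free catalyst + target (k = 71.0 h⁻¹)
    partner + target → over-reaction product (k = 1.70 M⁻¹ h⁻¹)

Alder, with its spoil number of 31.5, holds 6.55% of target beside 18.6% of over-reaction product at 40 h, and removing the attack of partner on target lifts its target to 25.2%, which is part of why alder stands so low. That puts the ratio of over-reaction product to target in alder at 2.84. A neighbour of alder charged with 2.0 × 10⁻⁵ M of free catalyst has a spoil number of 78.8, and it ends with 1.13% of target beside 9.01% of over-reaction product, a ratio of 7.97.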